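The readings are calculated from invented constants; noise was put on by code.

The small charge of first nucleophile, 1.10 equiv against 5.00 equiv of second nucleophile, was where I began.

| flask | starting material | first nucleophile | second nucleophile | capture agent | temperature | remark | time |
|---|---|---|---|---|---|---|---|
| larch | 0.050 M | 1.1 equiv | 7.5 equiv | 0.015 M | 40 °C | run made earlier |  |
| Sunday's | 0.050 M | 1.10 equiv | 5.00 equiv | 0.0150 M | 40 °C |  | 2.0 min |
| Friday's | 0.050 M | 1.10 equiv | 5.00 equiv | 0.0150 M |  | at 65 °C until 40 s, from then on at 40 °C | 2.0 min |
| Saturday's | 0.050 M | 1.10 equiv | 5.00 equiv | 0.0150 M | 65 °C |  | 2.0 min |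

larch run (percent of the starting material charged)

| time / s | target / % | other capture product / % |
|---|---|---|
| 10.0 | 5.3 | 7.4 |
| 12.0 | 6.1 | 8.5 |
| 15.0 | 7.2 | 11.7 |
| 20.0 | 10.0 | 13.4 |
| 25.0 | 11.5 | 17.1 |

(standard deviation of a reading: 0.5 percentage points)

- the flask that comes out highest in share of target in all that became target or other capture product or trapped intermediate, or "all alike" when all lie within 1.5 percentage points (Sunday's / Friday's / Saturday's / all alike)
- share of target in all that became target or other capture product or trapped intermediate, Sunday's
- share of target in all that became target or other capture product or trapped intermediate, Friday's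
- share of target in all that became target or other capture product or trapped intermediate, Saturday's

- the earlier runs do not show what temperature does; that part of a forecast is a guess

Summed over its readings, the larch run gave target over other capture product as 0.690. I assumed that first nucleophile makes target and second nucleophile makes other capture product, which one run cannot test. With the larch charges, that gave 4.71 for S, the selectivity factor: rate of target over rate of other capture product, divided by first over second nucleophile present.

For Sunday's, the starting rate ratio was therefore 1.04. I assumed the whole charge would end in the two products, each taking half. Consumption then slows target by a factor 0.545 and other capture product by 0.900, so the ratio ends at 0.627. The mean of the two ratios, 0.831, gave me a share of 45.4%, with trapped intermediate set to nil. Heat was unreadable, so I gave Friday's and Saturday's the same figure and left the ranking open.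

The forecast differed, holding that “Target/other should then scale with second nucleophile”. It named Sunday's, with 28% (range 21% to 36%), 27% (19% to 36%) and 25% (16% to 36%).

The flasks gave 48.2% for Sunday's, 43.3% for Friday's and 43.3% for Saturday's, so Sunday's came out highest.

    second nucleophile + open intermediate → other capture product (k = 18.0 M⁻¹ s⁻¹, Ea = 58.0 kJ mol⁻¹)
    open intermediate + capture agent → trapped intermediate (k = 0.180 M⁻¹ s⁻¹, Ea = 56.0 kJ mol⁻¹)
    2 starting material → homo dimer (k = 0.160 M⁻¹ s⁻¹, Ea = 40.0 kJ mol⁻¹)
    first nucleophile + open intermediate → target (k = 86.0 M⁻¹ s⁻¹, Ea = 52.0 kJ mol⁻¹)
    starting material ⇌ open intermediate (K = 0.290, k = 0.0160 s⁻¹, Ea = 77.0 kJ mol⁻¹, ΔH = −50.0 kJ mol⁻¹)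
    (constants at 40 °C)

Changing only the second nucleophile in the larch run, at its last reading, moved the share from 40.2% to 49.9%, where the starting ratio reckons 51.0%. But S was read at 40 °C, and Friday's held 0.332% of starting material at its change of temperature, 0.667 min, so I scaled S by Friday's end ratio over the mean of its starting and end ratios reckoned with S, a factor 0.852. The neighbour of Friday's charged with 2.00 equiv of second nucleophile then starts at 2.21. At its end, 51.0% of first nucleophile and 84.6% of second nucleophile remained, which takes the ratio to 1.33. The mean of the two, 1.77, reckons a share of 63.9%. That neighbour gave 63.6%, with target at 53.9% and other capture product at 30.8%.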